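All constants belong to no real substance, and the outcome is calculated.

**Late times.** Late in this flask the electrophile slows, and I began by asking how far it gets.

electrophile 20 mM; nucleophile 1.20 equiv; time 10 min

    nucleophile + acid set free ⇌ protonated nucleophile, settled at all times (K1 = 24700 L mol⁻¹)
    electrophile + nucleophile → acid set free + target (k2 = 0.301 L mol⁻¹ s⁻¹)
    acid set free → by-product carried off (k3 = 0.00539 s⁻¹)
    2 free base → self-condensation product (k4 = 0.0254 L mol⁻¹ s⁻¹)
    acid set free + free base ⇌ salt of the base, settled at all times (K5 = 47500 L mol⁻¹)

* the equivalents of free base at which the part of the electrophile that has reacted at 10 min is just 70 %

**The ceiling.** Each electrophile that reacts uses one nucleophile and sets free one acid, and with 593 as the binding constant times the starting nucleophile, I took that acid as bound to a second partner, nucleophile or free base. I set aside the two side steps. The ceiling number is half the summed equivalents of nucleophile and free base, the part of the electrophile that can react, with those two steps aside, before free partners run out. Without base it is 60.0 %, so in this reckoning nucleophile is the limiting reagent despite its excess. In the same reckoning, reaching 70.0 % takes at least 0.200 equiv of base.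

**The clock.** One number was not enough: the ceiling says how far, not how soon. I integrated the second-order rate, counting every free partner as nucleophile, for a trial charge of 0.300 equiv, with ceiling 75.0 %. That gave 8.33 min to the wanted part, shorter than the run. The spare 1.67 min had to cover the free partners that are in truth free base, whose binding constant for acid is 1.92 times that of nucleophile. I committed to about 0.300 equiv.

**The result.** The forecast said 0.34 equiv, in the words “acid is shared”. The simulation gave 0.327 equiv, where the ceiling number stands at 76.3 %. That number sets the side steps aside: at 30.0 min this flask had used 79.5 % of the electrophile charged, more than the ceiling number. At 10.0 min in this flask, free nucleophile was 8.31 % of its charge and free base 11.1 % of its charge. Together that is 0.136 equiv, against 0.127 equiv from twice the gap below the ceiling. In the flask with twice the free base, the ceiling number is 92.7 %, and the electrophile reacted at the end of that run was 75.7 %.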